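## Structural features

The target is a biflavanoid in which a 7,4'-dihydroxyflavan-3-ol (upper unit: resorcinol-type ring A, pyran ring C, aryl ring B) is joined by a single C4–C8' bond to a 5,7,4'-trihydroxyflavan-3-ol (lower unit: phloroglucinol-type ring D, pyran ring F, aryl ring E). Ring C carries three contiguous stereocentres, C2 (R), C3 (S) and C4 (S), all trans, and ring F carries two, C2' (S) and C3' (R), also trans. The two clusters face each other across the hindered C4–C8' aryl bond and belong to opposite series ((2R,3S) above, (2S,3R) below), so neither can be expected to control the other and the two halves cannot come from one chiral source. Fragile elements are the six free phenols (most of all on ring D), the benzylic aryl ether bonds O1–C2 and O1'–C2' (each attached to a para-oxygenated aryl ring and therefore ionisable), and the acid-labile interflavan bond. The real difficulty lies at ring D: C8' and C6' are nearly equivalent sites, ring F must close onto the C8a' oxygen and not the C5' oxygen, and C4 must carry a di-ortho-substituted aryl group trans to the C3 hydroxyl. The key step exploits three features: the C8a' oxygen together with the C4a'–C4' methylene is an ortho-quinone methide pattern, C3' maps onto the α-carbon of an α-alkoxy aldehyde, and C2' sits at the aldehyde oxidation level as the lactol carbon of ring F, ready to accept ring E.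

## Logic of the disconnections

28 from 27. The six O–benzyl bonds are cut last. All phenols and the C3' hydroxyl stay masked as one kind of ether, so the free polyphenol never meets acid, base or oxidant. The forward step must cleave five aryl benzyl ethers and one alkyl benzyl ether without touching O1–C2, O1'–C2' or C4–C8'.

27 from 25. The O1'–C2' bond of ring F is cut, because C2' is benzylic to ring E and para to oxygen and therefore easy to ionise. Ring F becomes an open chain and C2' need not be made selectively in 25. The forward closure must use only the C8a' oxygen, must give the trans relationship to the C3' benzyloxy group, and must not ionise the analogous O1–C2 bond.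

25 from 23 and 24. The bond from C2' to ring E is cut. Ring E becomes an aryl Grignard reagent and C2' an aldehyde carbon held as a lactol. The lower unit shrinks to a three-carbon chain on ring D. The organometallic must open the lactol and add in the presence of a free C3 hydroxyl without epimerising C3'.

23 from 18 and 19 (key disconnection). C3'–C4' and O1'–C2' are cut together, which removes ring F and the C3' stereocentre and leaves a 2-(tosylmethyl)phenol and a two-carbon aldehyde. The forward step needs one quinone methide, one ring closure and catalyst control at C3'. For that reason 18 carries benzyl ethers on both C5' and C7'. A free C7' hydroxyl would sit para to the tosylmethyl carbon and could expel sulfinate just as well, so the C8a' oxygen is the only possible quinone methide oxygen only when C7' is capped. A second free phenol would also leave an acidic, deactivating site on the quinone methide and a more nucleophilic ring D able to capture it.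

18 from 16, and 16 from 14. The C4'–S bond is cut back to the alcohol oxidation level (17, made and consumed in one flask), and this is traced to 16. The C4a'–C4' bond is then cut to a formaldehyde equivalent. With C7' as an ether, ring D of 14 is unsymmetrical, so the one-carbon unit must be placed ortho to the only phenol. This is the price of capping C7' in 18. It is paid with a chelation-controlled ortho-formylation, because an acid-mediated substitution could also go para, at C6'. The carbon arrives at the aldehyde level because the magnesium-bound alkoxide 15 that delivers it is oxidised in the flask as it forms. The free benzylic alcohol is therefore produced only once, by reduction, at the moment it is needed.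

14 from 13, and 13 from 11. The methoxymethyl ether is restored on the C8a' oxygen, then the C3–O and C4–H bonds are cut back to the C3=C4 alkene. One stereocentre (C2) then controls two. The forward addition must come anti to the C2 aryl group and deliver H and the oxygen precursor syn.

11 from 9, and 9 from 4 and 6. Rehydration at C4 and cutting C4–C8' separate the upper unit as a ketone from ring D as an aryl nucleophile (7, then 8, generated from 6). The hindered C4–aryl bond is made at an sp2 carbon and its stereochemistry is postponed. The metal must sit next to the methoxymethoxy group of 6, and addition must outrun enolisation of 4, which would open ring C and erase C2.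

4 from 2 and 3. The bond from C2 to ring B is cut. An aryl boronic acid and a chromone are both flat, so C2 is set by a chiral catalyst alone.

2 from 1, and 6 from 5. Only O-alkyl bonds are cut. 5 already has two benzyl ethers and one free hydroxyl, so no statistical differentiation of a symmetrical triol is needed.

## Other disconnections considered

Alternative 1: The cut goes through ring D. C8'–C8a' and C6'–C7' are new bonds and C4a'–C8a' is broken and re-formed. In the forward direction cyclobutenone A3 would be heated with alkyne A2. A3 is a 3-silyloxycyclobutenone carrying the C4'–C3'–C2'–ring E chain as a trans-acetonide on its sp3 carbon. A2 is the tri-O-benzyl upper unit with a (triisopropylsilyloxy)ethynyl group on C4. Ring opening of A3 to a vinylketene, [2+2] addition to the alkyne, a second four-electron opening and a six-electron closure would give phenol A1.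
- In favour: every substituent of the hexasubstituted ring D is placed by the connectivity of A2 and A3. The interflavan bond is at C8' by construction and only the C8a' oxygen is free. The regiochemical questions that the chosen plan answers with directing effects (metalation of 6, formylation of 14) do not arise, and on this point the alternative is the better plan. The cascade is also neutral, which is at least equal to the chosen route in sparing ionisable benzylic ethers.
- Against: A2 needs an ynol silyl ether on the all-trans C4 stereocentre. A3 is a sensitive four-membered ring with a benzylic acetonide. The cascade needs prolonged heating. A1 is still open at ring F, so acetonide cleavage, selective activation of the C2' hydroxyl, closure with inversion and desilylation must follow.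
- Comparison: in step economy the alternative is clearly longer, since both partners are multistep and the lower stereocentres need a separate asymmetric oxidation. The chosen plan starts ring D from a commercial phenol and sets C3' in the step that closes ring F.

Alternative 2: Both aryl–oxygen bonds of the pyran rings, O1–C8a and O1'–C8a', are cut, which leads to the open-chain dibromo diol A5. CuI with a phenanthroline ligand and Cs2CO3 would couple the C2 and C2' benzylic alkoxides with the aryl bromides on C8a and C8a' and close rings C and F in one operation to the hepta-O-benzyl ether A4.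
- In favour: the new bonds are made at aromatic carbons, so C2 and C2' keep the configuration they have in A5. At C2' this is better than the chosen plan, which passes through cation 26 and relies on a trans preference. A4 is one hydrogenolysis from 28, equal to the chosen endgame.
- Against: all five stereocentres must be set in an acyclic chain, including C4 with its two aryl groups, both ortho-brominated. The stereochemical problem is moved and not solved. Secondary benzylic alkoxides under hot basic copper conditions can be oxidised or can fragment, the C8a' bromide is flanked by two ortho substituents, and both closures must succeed.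
- Comparison: on mechanism the alternative is cleaner at the ring-closing stage, with no carbocation. On structure it gives no help with ring D regiochemistry or with C4. On step economy it should be longer because of A5.

Alternative 3: Ring C is cut at C3–C4 and O1–C2. The ortho-quinone methide A7 of ring A, whose methide carbon C4 already carries the complete lower unit through C8', would add the (E)-styrene A8 in a hetero-[4+2] reaction. The silicon-bearing carbon bonds to C4 and the benzylic carbon to O1. The benzyldimethylsilyl group of product A6 would later be oxidised to the C3 hydroxyl with retention.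
- In favour: it is the most convergent plan. It forms ring C and three stereocentres in one step, translates the E geometry of A8 into the 2,3-trans relationship, and uses the β-silyl effect and the para-oxygenated aryl group to fix the regiochemistry. In bonds and stereocentres formed per step it is better than the chosen plan.
- Against: the face of A7 that is attacked, and with it the absolute configuration of C2, C3 and C4, is decided only by the remote lower stereocentres across a rotating bond. Endo/exo selectivity decides the 3,4 relationship. A vinylsilane is a modest partner for a stabilised aryl-substituted quinone methide. The lower unit, which is of the less common enantiomeric series, must be made separately and functionalised at C8' in competition with C6'.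
- Comparison: the chosen plan is longer in the upper half, but it sets the absolute configuration of each half with its own catalyst (steps 2 and 10) and derives C3 and C4 from C2 by a stereospecific syn addition. That is the more reliable control for the single enantiomer required.

Key step: step 10

Assumptions (remarks on the chemistry):
- Atom labels follow flavanoid usage: the upper unit is unprimed (rings A, C, B), the lower unit primed (rings D, F, E).
- The (R)-configured pyridine–oxazoline ligand in step 2 is assigned by analogy with the facial sense known for 3-substituted cyclohexenones. If the sense is the opposite, the antipodal ligand is used and nothing else changes.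
- The enamine in step 10 is assumed to react through its E geometry, as α-alkoxy aldehydes normally do in this type of catalysis.
- 24 is taken as a commercial THF solution.

## Route

Step 1
Reactants: 1 7-hydroxychromone
Product: 2 7-benzyloxychromone
Conditions: BnBr, K2CO3, acetone, reflux
Reagents that add atoms: benzyl bromide, BrCc1ccccc1
Why: Williamson ether synthesis on the acidic 7-hydroxyl; carbonate in acetone should not open the pyrone ring.

Step 2
Reactants: 2 7-benzyloxychromone; 3 4-benzyloxyphenylboronic acid
Product: 4 (2S)-7-benzyloxy-2-(4-benzyloxyphenyl)chroman-4-one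
Conditions: Pd(OCOCF3)2 (5 mol%), (R)-t-BuPyOx (6 mol%), NH4PF6 (30 mol%), H2O (5 equiv), ClCH2CH2Cl, 60 °C
Reagents that add atoms: none
Why: Enantioselective conjugate addition of an arylboronic acid to a chromone under divalent palladium catalysis (aryl–palladium insertion into C2=C3, then protonolysis of the palladium enolate). The pyridine–oxazoline ligand differentiates the enone faces and should set C2 as S, and the absence of base avoids the ring opening that racemises flavanones.

Step 3
Reactants: 5 3,5-bis(benzyloxy)phenol
Product: 6 1,3-bis(benzyloxy)-5-(methoxymethoxy)benzene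
Conditions: NaH, MOMCl, DMF, 0 °C → rt
Reagents that add atoms: chloromethyl methyl ether, COCCl
Why: O-alkylation of the sodium phenoxide; the methoxymethyl ether is chosen because it is the strongest ortho-director on the ring and is later removed by dilute acid without touching benzyl ethers.

Step 4
Reactants: 6 1,3-bis(benzyloxy)-5-(methoxymethoxy)benzene; 4 (2S)-7-benzyloxy-2-(4-benzyloxyphenyl)chroman-4-one
Product: 9 (2S,4RS)-4-[2,4-bis(benzyloxy)-6-(methoxymethoxy)phenyl]-7-benzyloxy-2-(4-benzyloxyphenyl)chroman-4-ol, via aryllithium 7 (not isolated), via arylcerium dichloride 8 (not isolated)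
Conditions: n-BuLi, THF, 0 °C; CeCl3 (anhydrous), −78 °C; then 4, −78 → −40 °C; aq. NH4Cl
Reagents that add atoms: none
Why: Directed ortho-metalation next to the methoxymethoxy group (the site flanked by OMOM and OBn should be preferred over the one between two weaker benzyloxy directors), transmetalation to the weakly basic organocerium, and 1,2-addition to the ketone. The cerium reagent should suppress enolisation at C3 and so protect C2; the configuration of the new carbinol carbon is irrelevant because it is removed in step 5.

Step 5
Reactants: 9 (2S,4RS)-4-[2,4-bis(benzyloxy)-6-(methoxymethoxy)phenyl]-7-benzyloxy-2-(4-benzyloxyphenyl)chroman-4-ol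
Product: 11 (2S)-4-[2,4-bis(benzyloxy)-6-(methoxymethoxy)phenyl]-7-benzyloxy-2-(4-benzyloxyphenyl)-2H-chromene, via sulfamate ester 10 (not isolated)
Conditions: Burgess reagent (MeO2CN(−)SO2N(+)Et3), THF, rt → 50 °C
Reagents that add atoms: none
Why: Burgess dehydration of a tertiary benzylic alcohol through its sulfamate ester; only C3 carries β-hydrogen, so a single alkene can form. The neutral conditions avoid acid that could ionise the allylic O1–C2 bond of the 2H-chromene and erase C2.

Step 6
Reactants: 11 (2S)-4-[2,4-bis(benzyloxy)-6-(methoxymethoxy)phenyl]-7-benzyloxy-2-(4-benzyloxyphenyl)-2H-chromene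
Product: 13 (2R,3S,4S)-4-[2,4-bis(benzyloxy)-6-(methoxymethoxy)phenyl]-7-benzyloxy-2-(4-benzyloxyphenyl)chroman-3-ol, via alkylborane 12 (not isolated)
Conditions: BH3·THF, THF, 0 °C → rt; then NaOH (aq.), H2O2, 0 °C → rt
Reagents that add atoms: hydrogen peroxide, OO
Why: Hydroboration–oxidation of the trisubstituted styrene-type alkene: boron should add to the less substituted C3 from the face opposite the C2 aryl group, with hydrogen going to C4 on the same face (syn addition). Oxidation with retention then gives the 2,3-trans-3,4-trans alcohol, setting C3 (S) and C4 (S) in one operation.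

Step 7
Reactants: 13 (2R,3S,4S)-4-[2,4-bis(benzyloxy)-6-(methoxymethoxy)phenyl]-7-benzyloxy-2-(4-benzyloxyphenyl)chroman-3-ol
Product: 14 (2R,3S,4S)-4-[2,4-bis(benzyloxy)-6-hydroxyphenyl]-7-benzyloxy-2-(4-benzyloxyphenyl)chroman-3-ol
Conditions: HCl (3 M aq.), MeOH–THF, 45 °C
Reagents that add atoms: none
Why: Acid-catalysed acetal cleavage of the aryl methoxymethyl ether, with methanol trapping the formaldehyde unit; benzyl ethers and the secondary alcohol are inert, and the 5-deoxy ring A makes the C4–aryl bond tolerant of dilute acid.

Step 8
Reactants: 14 (2R,3S,4S)-4-[2,4-bis(benzyloxy)-6-hydroxyphenyl]-7-benzyloxy-2-(4-benzyloxyphenyl)chroman-3-ol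
Product: 16 4,6-bis(benzyloxy)-3-[(2R,3S,4S)-7-benzyloxy-2-(4-benzyloxyphenyl)-3-hydroxychroman-4-yl]-2-hydroxybenzaldehyde, via magnesium aryloxide–alkoxide chelate 15 (not isolated)
Conditions: MgCl2 (anhydrous), Et3N, (CH2O)n, THF, reflux; then 1 M HCl
Reagents that add atoms: formaldehyde (as paraformaldehyde), C=O
Why: Magnesium-mediated ortho-formylation of a phenol: formaldehyde is delivered inside the magnesium phenoxide to the only free ortho position (C4a') and gives the magnesium-bound benzylic alkoxide 15, which a second formaldehyde oxidises by hydride transfer before it can be set free as the alcohol. C6' is not ortho to a free hydroxyl and cannot react by this pathway, and the aliphatic C3 hydroxyl is not ionised by Et3N. The stable aldehyde is the isolable checkpoint at which the position of the new carbon can be confirmed.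

Step 9
Reactants: 16 4,6-bis(benzyloxy)-3-[(2R,3S,4S)-7-benzyloxy-2-(4-benzyloxyphenyl)-3-hydroxychroman-4-yl]-2-hydroxybenzaldehyde
Product: 18 (2R,3S,4S)-4-{4,6-bis(benzyloxy)-2-hydroxy-3-[(4-methylphenyl)sulfonylmethyl]phenyl}-7-benzyloxy-2-(4-benzyloxyphenyl)chroman-3-ol, via salicyl alcohol 17 (not isolated)
Conditions: NaBH4, THF–MeOH, 0 °C; then p-TolSO2Na, HCO2H–H2O, rt
Reagents that add atoms: sodium p-toluenesulfinate, Cc1ccc(S(=O)[O-])cc1.[Na+]
Why: Borohydride reduction of the salicylaldehyde gives the free, electron-rich salicyl alcohol 17, which is too prone to self-condensation to isolate. Acidification in the presence of sulfinate should convert it by S-alkylation into the benzylic sulfone (substitution of a 2-hydroxybenzyl alcohol by a sulfinic acid), the sulfone being the irreversible product.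

Step 10
Reactants: 18 (2R,3S,4S)-4-{4,6-bis(benzyloxy)-2-hydroxy-3-[(4-methylphenyl)sulfonylmethyl]phenyl}-7-benzyloxy-2-(4-benzyloxyphenyl)chroman-3-ol; 19 benzyloxyacetaldehyde
Product: 23 (2RS,3R)-3,5,7-tris(benzyloxy)-8-[(2R,3S,4S)-7-benzyloxy-2-(4-benzyloxyphenyl)-3-hydroxychroman-4-yl]chroman-2-ol, via enamine 20 (not isolated), via ortho-quinone methide 21 (not isolated), via hydroxy aldehyde 22 (not isolated)
Conditions: (S)-2-[diphenyl(trimethylsilyloxy)methyl]pyrrolidine (20 mol%), Cs2CO3, CH2Cl2, 0 °C → rt; 19 in excess (3 equiv)
Reagents that add atoms: none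
Why: Cs2CO3 deprotonates the single free phenol (C8a'–OH) of 18 and 1,4-elimination of p-toluenesulfinate gives ortho-quinone methide 21, while the secondary amine condenses with 19 to the E-enamine 20. The enamine carbon that becomes C3' adds to the exocyclic methylene C4' in a Michael reaction that restores the aromaticity of ring D, and hydrolysis of the iminium ion releases aldehyde 22 and the catalyst. The C8a' phenol then adds to the aldehyde carbon in a 6-exo-trig hemiacetalisation that closes ring F (O1'–C2') and gives 23 as an anomeric mixture. The closest known reaction type is the diarylprolinol silyl ether-catalysed addition of enolisable aldehydes to ortho-quinone methides released from 2-(sulfonylmethyl)phenols, which ends in chroman-2-ols. C3' is set by the catalyst: the diphenyl(silyloxy)methyl group shields one face of the anti E-enamine, so C4' attaches to the open face, which for the (S)-catalyst corresponds to R at C3'; the stereocentres of ring C are too remote to interfere, and C2' is left uncontrolled because it is made planar again in steps 11 and 12. The step needs regioselectivity and chemoselectivity: only the C8a' oxygen is free (C5' and C7' are benzyl ethers), so one quinone methide and one ring closure are possible and the 4→8 connectivity is fixed, while the heterogeneous base keeps the quinone methide concentration low and the excess aldehyde lets enamine capture outrun self-condensation. Closure to the lactol also masks the α-benzyloxy aldehyde and so protects C3' from epimerisation.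

Step 11
Reactants: 23 (2RS,3R)-3,5,7-tris(benzyloxy)-8-[(2R,3S,4S)-7-benzyloxy-2-(4-benzyloxyphenyl)-3-hydroxychroman-4-yl]chroman-2-ol; 24 4-benzyloxyphenylmagnesium bromide
Product: 25 (1RS,2R)-2-benzyloxy-1-(4-benzyloxyphenyl)-3-{4,6-bis(benzyloxy)-3-[(2R,3S,4S)-7-benzyloxy-2-(4-benzyloxyphenyl)-3-hydroxychroman-4-yl]-2-hydroxyphenyl}propan-1-ol
Conditions: 24 (5 equiv), THF, 0 °C → rt; aq. NH4Cl
Reagents that add atoms: none
Why: Grignard addition to a lactol: deprotonation opens the hemiacetal to the magnesium phenoxide–aldehyde, which is arylated at C2' faster than it can enolise, the excess reagent covering the two hydroxyl protons. Chelation between magnesium, the aldehyde oxygen and the C3' benzyloxy group should favour the syn (1R,2R) carbinol, but both C2' epimers are usable because step 12 passes through a planar cation.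

Step 12
Reactants: 25 (1RS,2R)-2-benzyloxy-1-(4-benzyloxyphenyl)-3-{4,6-bis(benzyloxy)-3-[(2R,3S,4S)-7-benzyloxy-2-(4-benzyloxyphenyl)-3-hydroxychroman-4-yl]-2-hydroxyphenyl}propan-1-ol
Product: 27 (2R,3S,4S)-7-benzyloxy-2-(4-benzyloxyphenyl)-4-[(2S,3R)-3,5,7-tris(benzyloxy)-2-(4-benzyloxyphenyl)chroman-8-yl]chroman-3-ol, via benzylic cation 26 (not isolated)
Conditions: TsOH·H2O (10 mol%), CH2Cl2, 4 Å MS, −20 → 0 °C
Reagents that add atoms: none
Why: Acid-catalysed intramolecular etherification through the para-benzyloxybenzyl cation: the C8a' phenol attacks C2' in a 6-exo-trig closure (the cation is an O-benzylated para-quinone methide) through a chair-like transition state with ring E and the C3' benzyloxy group both equatorial, so the 2',3'-trans isomer (C2' S) should be favoured kinetically and thermodynamically. The secondary benzylic carbinol ionises far more readily than the aryl ether bond O1–C2 or the C3 hydroxyl, so the upper unit should be untouched with catalytic acid at low temperature.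

Step 13
Reactants: 27 (2R,3S,4S)-7-benzyloxy-2-(4-benzyloxyphenyl)-4-[(2S,3R)-3,5,7-tris(benzyloxy)-2-(4-benzyloxyphenyl)chroman-8-yl]chroman-3-ol
Product: 28 (2R,3S,4S)-2-(4-hydroxyphenyl)-4-[(2S,3R)-3,5,7-trihydroxy-2-(4-hydroxyphenyl)chroman-8-yl]chroman-3,7-diol
Conditions: H2 (1 atm), Pd(OH)2/C, THF–MeOH, rt
Reagents that add atoms: none
Why: Hydrogenolysis of six benzyl ethers (five aryl, one alkyl) under neutral conditions; the cyclic benzylic aryl ethers O1–C2 and O1'–C2' and the C4–C8' bond are cleaved much more slowly than O-benzyl groups, and no acid or base is present that could epimerise the free polyphenol.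

## Compound list

1 | 7-hydroxychromone | O=c1ccoc2cc(O)ccc12 | starting material
2 | 7-benzyloxychromone | O=c1ccoc2cc(OCc3ccccc3)ccc12 | intermediate
3 | 4-benzyloxyphenylboronic acid | OB(O)c1ccc(OCc2ccccc2)cc1 | starting material
4 | (2S)-7-benzyloxy-2-(4-benzyloxyphenyl)chroman-4-one | c1ccccc1COc1ccc([C@H]2Oc3cc(OCc4ccccc4)ccc3C(=O)C2)cc1 | intermediate
5 | 3,5-bis(benzyloxy)phenol | Oc1cc(OCc2ccccc2)cc(OCc2ccccc2)c1 | starting material
6 | 1,3-bis(benzyloxy)-5-(methoxymethoxy)benzene | COCOc1cc(OCc2ccccc2)cc(OCc2ccccc2)c1 | intermediate
7 | [2,4-bis(benzyloxy)-6-(methoxymethoxy)phenyl]lithium | [Li]c1c(OCOC)cc(OCc2ccccc2)cc1OCc1ccccc1 | intermediate (not isolated)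
8 | dichloro[2,4-bis(benzyloxy)-6-(methoxymethoxy)phenyl]cerium | Cl[Ce](Cl)c1c(OCOC)cc(OCc2ccccc2)cc1OCc1ccccc1 | intermediate (not isolated)
9 | (2S,4RS)-4-[2,4-bis(benzyloxy)-6-(methoxymethoxy)phenyl]-7-benzyloxy-2-(4-benzyloxyphenyl)chroman-4-ol | c1ccccc1COc1ccc([C@H]2Oc3cc(OCc4ccccc4)ccc3C(O)(c3c(OCOC)cc(OCc4ccccc4)cc3OCc3ccccc3)C2)cc1 | intermediate
10 | C4 O-sulfamate of 9, methyl N-(alkoxysulfonyl)carbamate on the C4 oxygen (triethylammonium salt in the flask) | c1ccccc1COc1ccc([C@H]2Oc3cc(OCc4ccccc4)ccc3C(OS(=O)(=O)NC(=O)OC)(c3c(OCOC)cc(OCc4ccccc4)cc3OCc3ccccc3)C2)cc1 | intermediate (not isolated)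
11 | (2S)-4-[2,4-bis(benzyloxy)-6-(methoxymethoxy)phenyl]-7-benzyloxy-2-(4-benzyloxyphenyl)-2H-chromene | c1ccccc1COc1ccc([C@H]2Oc3cc(OCc4ccccc4)ccc3C(c3c(OCOC)cc(OCc4ccccc4)cc3OCc3ccccc3)=C2)cc1 | intermediate
12 | all-trans C3 borane corresponding to 13 (BH2 in place of the C3 hydroxyl, same spatial arrangement) | c1ccccc1COc1ccc([C@H]2Oc3cc(OCc4ccccc4)ccc3[C@@H](c3c(OCOC)cc(OCc4ccccc4)cc3OCc3ccccc3)[C@@H]2B)cc1 | intermediate (not isolated)
13 | (2R,3S,4S)-4-[2,4-bis(benzyloxy)-6-(methoxymethoxy)phenyl]-7-benzyloxy-2-(4-benzyloxyphenyl)chroman-3-ol | c1ccccc1COc1ccc([C@H]2Oc3cc(OCc4ccccc4)ccc3[C@@H](c3c(OCOC)cc(OCc4ccccc4)cc3OCc3ccccc3)[C@@H]2O)cc1 | intermediate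
14 | (2R,3S,4S)-4-[2,4-bis(benzyloxy)-6-hydroxyphenyl]-7-benzyloxy-2-(4-benzyloxyphenyl)chroman-3-ol | c1ccccc1COc1ccc([C@H]2Oc3cc(OCc4ccccc4)ccc3[C@@H](c3c(O)cc(OCc4ccccc4)cc3OCc3ccccc3)[C@@H]2O)cc1 | intermediate
15 | cyclic magnesium aryloxide–alkoxide of the ring D salicyl alcohol: 5,7-bis(benzyloxy)-8-[(2R,3S,4S)-7-benzyloxy-2-(4-benzyloxyphenyl)-3-hydroxychroman-4-yl]-4H-1,3,2-benzodioxamagnesine (Mg bridging the C8a' oxygen and the C4' oxygen) | c1ccccc1COc1ccc([C@H]2Oc3cc(OCc4ccccc4)ccc3[C@@H](c3c4O[Mg]OCc4c(OCc4ccccc4)cc3OCc3ccccc3)[C@@H]2O)cc1 | intermediate (not isolated)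
16 | 4,6-bis(benzyloxy)-3-[(2R,3S,4S)-7-benzyloxy-2-(4-benzyloxyphenyl)-3-hydroxychroman-4-yl]-2-hydroxybenzaldehyde | c1ccccc1COc1ccc([C@H]2Oc3cc(OCc4ccccc4)ccc3[C@@H](c3c(O)c(C=O)c(OCc4ccccc4)cc3OCc3ccccc3)[C@@H]2O)cc1 | intermediate
17 | (2R,3S,4S)-4-[4,6-bis(benzyloxy)-2-hydroxy-3-(hydroxymethyl)phenyl]-7-benzyloxy-2-(4-benzyloxyphenyl)chroman-3-ol | c1ccccc1COc1ccc([C@H]2Oc3cc(OCc4ccccc4)ccc3[C@@H](c3c(O)c(CO)c(OCc4ccccc4)cc3OCc3ccccc3)[C@@H]2O)cc1 | intermediate (not isolated)
18 | (2R,3S,4S)-4-{4,6-bis(benzyloxy)-2-hydroxy-3-[(4-methylphenyl)sulfonylmethyl]phenyl}-7-benzyloxy-2-(4-benzyloxyphenyl)chroman-3-ol | c1ccccc1COc1ccc([C@H]2Oc3cc(OCc4ccccc4)ccc3[C@@H](c3c(O)c(CS(=O)(=O)c4ccc(C)cc4)c(OCc4ccccc4)cc3OCc3ccccc3)[C@@H]2O)cc1 | intermediate (key-step precursor)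
19 | benzyloxyacetaldehyde | O=CCOCc1ccccc1 | starting material
20 | (S)-1-[(E)-2-(benzyloxy)ethenyl]-2-[diphenyl(trimethylsilyloxy)methyl]pyrrolidine | C[Si](C)(C)OC(c1ccccc1)(c1ccccc1)[C@@H]1CCCN1/C=C/OCc1ccccc1 | intermediate (not isolated)
21 | 3,5-bis(benzyloxy)-2-[(2R,3S,4S)-7-benzyloxy-2-(4-benzyloxyphenyl)-3-hydroxychroman-4-yl]-6-methylidenecyclohexa-2,4-dien-1-one | c1ccccc1COc1ccc([C@H]2Oc3cc(OCc4ccccc4)ccc3[C@@H](C3=C(OCc4ccccc4)C=C(OCc4ccccc4)C(=C)C3=O)[C@@H]2O)cc1 | intermediate (not isolated)
22 | (2R)-2-benzyloxy-3-{4,6-bis(benzyloxy)-3-[(2R,3S,4S)-7-benzyloxy-2-(4-benzyloxyphenyl)-3-hydroxychroman-4-yl]-2-hydroxyphenyl}propanal | c1ccccc1COc1ccc([C@H]2Oc3cc(OCc4ccccc4)ccc3[C@@H](c3c(O)c(C[C@@H](OCc4ccccc4)C=O)c(OCc4ccccc4)cc3OCc3ccccc3)[C@@H]2O)cc1 | intermediate (not isolated)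
23 | (2RS,3R)-3,5,7-tris(benzyloxy)-8-[(2R,3S,4S)-7-benzyloxy-2-(4-benzyloxyphenyl)-3-hydroxychroman-4-yl]chroman-2-ol | c1ccccc1COc1ccc([C@H]2Oc3cc(OCc4ccccc4)ccc3[C@@H](c3c(OCc4ccccc4)cc(OCc4ccccc4)c4c3OC(O)[C@H](OCc3ccccc3)C4)[C@@H]2O)cc1 | intermediate (key-step product)
24 | 4-benzyloxyphenylmagnesium bromide | Br[Mg]c1ccc(OCc2ccccc2)cc1 | starting material
25 | (1RS,2R)-2-benzyloxy-1-(4-benzyloxyphenyl)-3-{4,6-bis(benzyloxy)-3-[(2R,3S,4S)-7-benzyloxy-2-(4-benzyloxyphenyl)-3-hydroxychroman-4-yl]-2-hydroxyphenyl}propan-1-ol | c1ccccc1COc1ccc([C@H]2Oc3cc(OCc4ccccc4)ccc3[C@@H](c3c(O)c(C[C@@H](OCc4ccccc4)C(O)c4ccc(OCc5ccccc5)cc4)c(OCc4ccccc4)cc3OCc3ccccc3)[C@@H]2O)cc1 | intermediate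
26 | para-benzyloxybenzyl cation at C2' derived from 25 | c1ccccc1COc1ccc([C@H]2Oc3cc(OCc4ccccc4)ccc3[C@@H](c3c(O)c(C[C@@H](OCc4ccccc4)[CH+]c4ccc(OCc5ccccc5)cc4)c(OCc4ccccc4)cc3OCc3ccccc3)[C@@H]2O)cc1 | intermediate (not isolated)
27 | (2R,3S,4S)-7-benzyloxy-2-(4-benzyloxyphenyl)-4-[(2S,3R)-3,5,7-tris(benzyloxy)-2-(4-benzyloxyphenyl)chroman-8-yl]chroman-3-ol | c1ccccc1COc1ccc([C@H]2Oc3cc(OCc4ccccc4)ccc3[C@@H](c3c(OCc4ccccc4)cc(OCc4ccccc4)c4c3O[C@@H](c3ccc(OCc5ccccc5)cc3)[C@H](OCc3ccccc3)C4)[C@@H]2O)cc1 | intermediate
28 | (2R,3S,4S)-2-(4-hydroxyphenyl)-4-[(2S,3R)-3,5,7-trihydroxy-2-(4-hydroxyphenyl)chroman-8-yl]chroman-3,7-diol | Oc1ccc([C@H]2Oc3cc(O)ccc3[C@@H](c3c(O)cc(O)c4c3O[C@@H](c3ccc(O)cc3)[C@H](O)C4)[C@@H]2O)cc1 | target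

## Step count and least certain steps

Total step count: 13. Longest linear sequence: 12 steps (steps 1, 2 and 4 to 13, from 1 to 28); step 3 is the one-step side branch from 5.

Step 10 (key step). The most likely failure is that the transient ortho-quinone methide is consumed by self-condensation or by re-addition of sulfinate before the modestly nucleophilic enamine captures it. The other concern is erosion of facial selectivity if the α-benzyloxy enamine reacts partly through its minor geometry. The fallback replaces catalyst control with auxiliary control and a far more reactive nucleophile. It sets out from 18. The lithium enolate of (S)-4-benzyl-3-(benzyloxyacetyl)oxazolidin-2-one (LiN(SiMe3)2, THF, −78 → 0 °C, used in excess to cover the two hydroxyl protons) should trigger sulfinate loss and add to the quinone methide anti to the benzyl group of the chelated Z-enolate. The liberated C8a' phenoxide should then cleave the imide by lactonisation to (3R)-3,5,7-tris(benzyloxy)-8-[(2R,3S,4S)-7-benzyloxy-2-(4-benzyloxyphenyl)-3-hydroxychroman-4-yl]chroman-2-one F1. Reduction of this aryl lactone with i-Bu2AlH in CH2Cl2 at −78 °C should return the route at 23.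

Step 12. The most likely failure is insufficient trans selectivity in the capture of cation 26, since the intrinsic preference for the diequatorial ring is only moderate. If the acid is pushed towards equilibration, partial ionisation of the O1–C2 bond could also scramble C2. The fallback is a stereospecific closure that avoids the cation. It sets out from 25, using its syn (1R,2R) component, which chelation control in step 11 should make the major one, and it returns at 27. PPh3 and DIAD in THF at 0 °C should activate the benzylic C2' hydroxyl, which is less hindered than the C3 hydroxyl, and the C8a' phenol should displace it with inversion (Mitsunobu etherification). No new compound is involved.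

Step 4. The most likely failure is loss of regiocontrol in the metalation (lithiation between the two benzyloxy groups or at a benzylic position). A second risk is proton transfer from C3 of 4 to the hindered aryl nucleophile, followed by opening of the enolate to the chalcone phenoxide, which would erase C2. The fallback fixes the metal position through a halogen and sets out from 5. Amine-mediated ortho-bromination of the phenol (NBS with catalytic i-Pr2NH in CH2Cl2 at 0 °C) should give 3,5-bis(benzyloxy)-2-bromophenol F2. MOMCl and NaH should then give 1,5-bis(benzyloxy)-2-bromo-3-(methoxymethoxy)benzene F3. Bromine–lithium exchange with n-BuLi in THF at −78 °C generates 7 cold and within minutes, and the route continues from 7 as in step 4.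

Step 6. The most likely failure is sluggish or poorly face-selective addition of borane to the hindered trisubstituted alkene, which is flanked by a twisted, di-ortho-substituted aryl ring. This would give 2,3-cis material or need temperatures at which the β-oxygenated borane can fragment. The fallback forms the C4–C8' bond by cation capture instead. It sets out from 4 (with 5 as the nucleophile) and returns at 14. Soft enolisation of 4 (TMSOTf, Et3N, CH2Cl2, 0 °C) should give (2S)-7-benzyloxy-2-(4-benzyloxyphenyl)-4-(trimethylsilyloxy)-2H-chromene F4. Rubottom oxidation with dimethyldioxirane anti to the C2 aryl group, with a desilylating work-up, should give (2R,3R)-7-benzyloxy-2-(4-benzyloxyphenyl)-3-hydroxychroman-4-one F5. Reduction with NaBH4 should give (2R,3S,4RS)-7-benzyloxy-2-(4-benzyloxyphenyl)chroman-3,4-diol F6. Ionisation of this diol at C4 with catalytic TsOH in CH2Cl2 in the presence of 5 should alkylate 5 ortho to its hydroxyl, trans to the C3 hydroxyl, and deliver 14. Regiochemistry on 5 and the 3,4-trans preference are then matters of selectivity, not of mechanism.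

Step 8. The most likely failure is slow formaldehyde transfer at C4a', a position flanked on both sides in a magnesium phenoxide that is itself crowded by the neighbouring flavanyl group. The result would be incomplete conversion or methylene-bridged by-products. The fallback is a direct acid-mediated three-component sulfonylmethylation. It sets out from 14 and returns at 18. Paraformaldehyde and p-TolSO2Na in HCO2H–H2O–THF at rt should place the tosylmethyl group by electrophilic substitution, and this also saves step 9. Regiochemistry then rests on the innate preference for the less hindered C4a' over C6', which lies between two benzyloxy groups. Any para isomer would have to be separated. No new compound is involved.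

## Further compounds

F1 | step 10 | (3R)-3,5,7-tris(benzyloxy)-8-[(2R,3S,4S)-7-benzyloxy-2-(4-benzyloxyphenyl)-3-hydroxychroman-4-yl]chroman-2-one | c1ccccc1COc1ccc([C@H]2Oc3cc(OCc4ccccc4)ccc3[C@@H](c3c(OCc4ccccc4)cc(OCc4ccccc4)c4c3OC(=O)[C@H](OCc3ccccc3)C4)[C@@H]2O)cc1
F0 | step 12 | none | none
F2 | step 4 | 3,5-bis(benzyloxy)-2-bromophenol | Oc1cc(OCc2ccccc2)cc(OCc2ccccc2)c1Br
F3 | step 4 | 1,5-bis(benzyloxy)-2-bromo-3-(methoxymethoxy)benzene | COCOc1cc(OCc2ccccc2)cc(OCc2ccccc2)c1Br
F4 | step 6 | (2S)-7-benzyloxy-2-(4-benzyloxyphenyl)-4-(trimethylsilyloxy)-2H-chromene | c1ccccc1COc1ccc([C@H]2Oc3cc(OCc4ccccc4)ccc3C(O[Si](C)(C)C)=C2)cc1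
F5 | step 6 | (2R,3R)-7-benzyloxy-2-(4-benzyloxyphenyl)-3-hydroxychroman-4-one | c1ccccc1COc1ccc([C@H]2Oc3cc(OCc4ccccc4)ccc3C(=O)[C@@H]2O)cc1
F6 | step 6 | (2R,3S,4RS)-7-benzyloxy-2-(4-benzyloxyphenyl)chroman-3,4-diol | c1ccccc1COc1ccc([C@H]2Oc3cc(OCc4ccccc4)ccc3C(O)[C@@H]2O)cc1
F0 | step 8 | none | none
A1 | alternative 1 | ring D phenol with free C8a' hydroxyl, triisopropylsilyl ethers on C5' and C7', the trans-acetonide side chain on C4a' and the tri-O-benzyl upper unit on C8' | c1ccccc1COc1ccc([C@H]2Oc3cc(OCc4ccccc4)ccc3[C@@H](c3c(O[Si](C(C)C)(C(C)C)C(C)C)cc(O[Si](C(C)C)(C(C)C)C(C)C)c(C[C@H]4OC(C)(C)O[C@@H]4c4ccc(OCc5ccccc5)cc4)c3O)[C@@H]2OCc2ccccc2)cc1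
A2 | alternative 1 | all-trans 3,7-bis(benzyloxy)-2-(4-benzyloxyphenyl)-4-[(triisopropylsilyloxy)ethynyl]chromane | c1ccccc1COc1ccc([C@H]2Oc3cc(OCc4ccccc4)ccc3[C@@H](C#CO[Si](C(C)C)(C(C)C)C(C)C)[C@@H]2OCc2ccccc2)cc1
A3 | alternative 1 | 4-{[trans-5-(4-benzyloxyphenyl)-2,2-dimethyl-1,3-dioxolan-4-yl]methyl}-3-(triisopropylsilyloxy)cyclobut-2-en-1-one | O=C1C=C(O[Si](C(C)C)(C(C)C)C(C)C)C1C[C@H]1OC(C)(C)O[C@@H]1c1ccc(OCc2ccccc2)cc1
A4 | alternative 2 | hepta-O-benzyl ether of 28 | c1ccccc1COc1ccc([C@H]2Oc3cc(OCc4ccccc4)ccc3[C@@H](c3c(OCc4ccccc4)cc(OCc4ccccc4)c4c3O[C@@H](c3ccc(OCc5ccccc5)cc3)[C@H](OCc3ccccc3)C4)[C@@H]2OCc2ccccc2)cc1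
A5 | alternative 2 | open-chain dibromo diol: hepta-O-benzyl precursor with free C2 and C2' hydroxyls and bromine on C8a and C8a' | c1ccccc1COc1ccc([C@@H](O)[C@@H](OCc2ccccc2)[C@@H](c2ccc(OCc3ccccc3)cc2Br)c2c(OCc3ccccc3)cc(OCc3ccccc3)c(C[C@@H](OCc3ccccc3)[C@@H](O)c3ccc(OCc4ccccc4)cc3)c2Br)cc1
A6 | alternative 3 | per-benzylated target with benzyldimethylsilyl in place of the C3 hydroxyl | c1ccccc1COc1ccc([C@H]2Oc3cc(OCc4ccccc4)ccc3[C@@H](c3c(OCc4ccccc4)cc(OCc4ccccc4)c4c3O[C@@H](c3ccc(OCc5ccccc5)cc3)[C@H](OCc3ccccc3)C4)[C@@H]2[Si](C)(C)Cc2ccccc2)cc1
A7 | alternative 3 | ring A ortho-quinone methide (3-benzyloxy-6-methylidenecyclohexa-2,4-dien-1-one) whose methide carbon carries the (2S,3R)-tetra-O-benzyl lower unit through C8' | O=C1C=C(OCc2ccccc2)C=CC1=Cc1c(OCc2ccccc2)cc(OCc2ccccc2)c2c1O[C@@H](c1ccc(OCc3ccccc3)cc1)[C@H](OCc1ccccc1)C2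
A8 | alternative 3 | (E)-benzyl{2-[4-(benzyloxy)phenyl]ethenyl}dimethylsilane | C[Si](C)(Cc1ccccc1)/C=C/c1ccc(OCc2ccccc2)cc1
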